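**Retrosynthetic overview**
1. Both arenes are bought. The pyran is the only ring built and it is closed last, by dehydrating a 3-hydroxyisochroman lactol that forms from an o-(hydroxymethyl)benzyl aryl 1,2-diketone.
2. The 1,2-diketone (its enol is an α-hydroxychalcone) is unmasked from an α-(methoxymethoxy)chalcone. The benzylic OH stays silylated until the enone is gone, so 5-exo oxa-Michael closure to a phthalan cannot occur.
3. Key C–C disconnection, C3–C4: crossed lithium-enolate aldol addition of 1-(2,4-dimethoxyphenyl)-2-(methoxymethoxy)ethanone to 2-(silyloxymethyl)-4,5-dimethoxybenzaldehyde, followed by acetylation and E1cB elimination.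
4. The aldehyde comes from 6-bromoveratraldehyde (reduction, TBDPS protection, Br/Li exchange with DMF). The ketone comes from 2-bromo-2',4'-dimethoxyacetophenone (formate displacement, MOM protection).

Assumption: the target (C20H20O6) has no stereocentre and is achiral, so there is no enantiomer to select. The aldol centres, the lactol centre and the enone geometry are all transient.

**Step 1**
Reactants: 1 2-bromo-4,5-dimethoxybenzaldehyde
Product: 2 (2-bromo-4,5-dimethoxyphenyl)methanol
Conditions: NaBH4, MeOH, 0 °C to rt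
Reagents that add atoms: none
Why: Borohydride carbonyl reduction is chemoselective for the aldehyde and leaves the aryl bromide and the methyl ethers untouched; no stereocentre is formed.

**Step 2**
Reactants: 2 (2-bromo-4,5-dimethoxyphenyl)methanol
Product: 3 [(2-bromo-4,5-dimethoxybenzyl)oxy](tert-butyl)diphenylsilane
Conditions: TBDPSCl, imidazole, DMF, rt
Reagents that add atoms: tert-butyl(chloro)diphenylsilane, CC(C)(C)[Si](Cl)(c1ccccc1)c1ccccc1
Why: Imidazole-promoted silyl ether protection of a primary alcohol gives a group that survives organolithiums, enolates, DBU and the dilute acid used later.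

**Step 3**
Reactants: 3 [(2-bromo-4,5-dimethoxybenzyl)oxy](tert-butyl)diphenylsilane
Product: 6 2-{[(tert-butyldiphenylsilyl)oxy]methyl}-4,5-dimethoxybenzaldehyde, via the aryllithium 4 (not isolated), via the lithium α-(dimethylamino)alkoxide 5 (not isolated)
Conditions: n-BuLi, THF, −78 °C, 20 min; DMF, −78 to 0 °C; cold 1 M aq HCl quench
Reagents that add atoms: N,N-dimethylformamide, CN(C)C=O
Why: Bromine–lithium exchange followed by Bouveault-type formylation is fast at −78 °C, where the bulky TBDPS group does not undergo retro-Brook O-to-C migration, and the tetrahedral adduct collapses to the aldehyde only on quench.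

**Step 4**
Reactants: 7 2-bromo-1-(2,4-dimethoxyphenyl)ethan-1-one
Product: 9 1-(2,4-dimethoxyphenyl)-2-hydroxyethan-1-one, via the formate ester 8 (not isolated)
Conditions: HCO2Na (4 equiv), EtOH–H2O 4:1, reflux
Reagents that add atoms: sodium formate, [Na+].[O-]C=O
Why: SN2 displacement of the activated phenacyl bromide by the weakly basic formate ion, then in situ solvolysis of the labile formate ester, gives the α-hydroxy ketone without strong base.

**Step 5**
Reactants: 9 1-(2,4-dimethoxyphenyl)-2-hydroxyethan-1-one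
Product: 10 1-(2,4-dimethoxyphenyl)-2-(methoxymethoxy)ethan-1-one
Conditions: MOMCl, i-Pr2NEt, CH2Cl2, 0 °C to rt
Reagents that add atoms: chloromethyl methyl ether, COCCl
Why: O-alkylation with the oxocarbenium-type electrophile (MOM acetal protection) needs only a hindered amine base, so the ketone is not enolised and the group is stable to LDA and DBU.

**Step 6**
Reactants: 10 1-(2,4-dimethoxyphenyl)-2-(methoxymethoxy)ethan-1-one; 6 2-{[(tert-butyldiphenylsilyl)oxy]methyl}-4,5-dimethoxybenzaldehyde
Product: 12 3-(2-{[(tert-butyldiphenylsilyl)oxy]methyl}-4,5-dimethoxyphenyl)-1-(2,4-dimethoxyphenyl)-3-hydroxy-2-(methoxymethoxy)propan-1-one (racemic syn/anti mixture), via the chelated (Z)-lithium enolate 11 (not isolated)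
Conditions: LDA (commercial solution, 1.1 equiv), THF, −78 °C, 45 min; then 6 in THF, −78 °C, 2 h; AcOH quench at −78 °C
Reagents that add atoms: none
Why: This directed crossed aldol addition of a quantitatively preformed enolate to a non-enolisable aldehyde has only one possible C–C coupling, and the two new stereocentres form as a racemic diastereomer mixture that needs no control because both are erased in step 8.

**Step 7**
Reactants: 12 the aldol adduct
Product: 13 1-(2-{[(tert-butyldiphenylsilyl)oxy]methyl}-4,5-dimethoxyphenyl)-3-(2,4-dimethoxyphenyl)-2-(methoxymethoxy)-3-oxopropyl acetate (racemic diastereomer mixture, used crude after aqueous work-up)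
Conditions: Ac2O, Et3N, DMAP (10 mol %), CH2Cl2, 0 °C to rt
Reagents that add atoms: acetic anhydride, CC(=O)OC(C)=O
Why: DMAP-catalysed acylation converts the electron-rich benzylic alcohol into a leaving group that is easier to handle than a sulfonate, and any premature elimination only delivers the next product.

**Step 8**
Reactants: 13 the β-acetoxy ketone
Product: 14 (Z)-3-(2-{[(tert-butyldiphenylsilyl)oxy]methyl}-4,5-dimethoxyphenyl)-1-(2,4-dimethoxyphenyl)-2-(methoxymethoxy)prop-2-en-1-one
Conditions: DBU (2 equiv), CH2Cl2, rt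
Reagents that add atoms: none
Why: E1cB elimination through the ketone enolate expels acetate and gives the conjugated α-alkoxy enone, mainly as the thermodynamic Z isomer (aryl trans to aroyl), and any E isomer converges in step 9.

**Step 9**
Reactants: 14 the α-(methoxymethoxy)enone
Product: 15 (Z)-3-(2-{[(tert-butyldiphenylsilyl)oxy]methyl}-4,5-dimethoxyphenyl)-1-(2,4-dimethoxyphenyl)-2-hydroxyprop-2-en-1-one (H-bonded enol tautomer of the propane-1,2-dione)
Conditions: 3 M aq HCl–THF 1:4, 45 °C, N2
Reagents that add atoms: none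
Why: Acid-catalysed acetal hydrolysis is fast here because the leaving group is an acidic, phenol-like enol, whereas the TBDPS ether is several orders of magnitude more acid-stable, so the Michael acceptor is dismantled before any free benzylic OH exists.

**Step 10**
Reactants: 15 the silylated α-hydroxychalcone
Product: 17 (2,4-dimethoxyphenyl)(3-hydroxy-6,7-dimethoxy-3,4-dihydro-1H-isochromen-3-yl)methanone (racemic lactol), via 1-(2,4-dimethoxyphenyl)-3-[2-(hydroxymethyl)-4,5-dimethoxyphenyl]propane-1,2-dione 16 (not isolated)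
Conditions: TBAF (1.2 equiv), AcOH (1.5 equiv), THF, 0 °C to rt
Reagents that add atoms: none
Why: Buffered fluoride desilylation frees the primary alcohol, which adds to the highly electrophilic C2 carbonyl of the diketone tautomer (ring–chain tautomerism, six-membered hemiketal), and the new stereocentre is racemic and is removed in step 11.

**Step 11**
Reactants: 17 the lactol
Product: 18 (2,4-dimethoxyphenyl)(6,7-dimethoxy-1H-isochromen-3-yl)methanone (target)
Conditions: p-TsOH·H2O (10 mol %), toluene, Dean–Stark reflux, N2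
Reagents that add atoms: none
Why: Acid-catalysed hemiketal dehydration with loss of a benzylic C4–H is driven by azeotropic water removal and by the fully conjugated aryl–enol ether–aroyl system, and it leaves no stereocentre.

**Compound list**
1 | 2-bromo-4,5-dimethoxybenzaldehyde | COc1cc(Br)c(C=O)cc1OC | starting material
2 | (2-bromo-4,5-dimethoxyphenyl)methanol | COc1cc(Br)c(CO)cc1OC | intermediate
3 | [(2-bromo-4,5-dimethoxybenzyl)oxy](tert-butyl)diphenylsilane | COc1cc(Br)c(CO[Si](c2ccccc2)(c2ccccc2)C(C)(C)C)cc1OC | intermediate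
4 | (2-{[(tert-butyldiphenylsilyl)oxy]methyl}-4,5-dimethoxyphenyl)lithium, formed in situ | COc1cc([Li])c(CO[Si](c2ccccc2)(c2ccccc2)C(C)(C)C)cc1OC | intermediate
5 | lithium (2-{[(tert-butyldiphenylsilyl)oxy]methyl}-4,5-dimethoxyphenyl)(dimethylamino)methanolate, formed in situ | COc1cc(C([O-])N(C)C)c(CO[Si](c2ccccc2)(c2ccccc2)C(C)(C)C)cc1OC.[Li+] | intermediate
6 | 2-{[(tert-butyldiphenylsilyl)oxy]methyl}-4,5-dimethoxybenzaldehyde | COc1cc(C=O)c(CO[Si](c2ccccc2)(c2ccccc2)C(C)(C)C)cc1OC | intermediate
7 | 2-bromo-1-(2,4-dimethoxyphenyl)ethan-1-one | COc1ccc(C(=O)CBr)c(OC)c1 | starting material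
8 | 2-(2,4-dimethoxyphenyl)-2-oxoethyl formate, formed in situ | COc1ccc(C(=O)COC=O)c(OC)c1 | intermediate
9 | 1-(2,4-dimethoxyphenyl)-2-hydroxyethan-1-one | COc1ccc(C(=O)CO)c(OC)c1 | intermediate
10 | 1-(2,4-dimethoxyphenyl)-2-(methoxymethoxy)ethan-1-one | COCOCC(=O)c1ccc(OC)cc1OC | intermediate
11 | lithium (Z)-1-(2,4-dimethoxyphenyl)-2-(methoxymethoxy)ethen-1-olate, formed in situ | [Li+].COCO/C=C(\[O-])c1ccc(OC)cc1OC | intermediate
12 | 3-(2-{[(tert-butyldiphenylsilyl)oxy]methyl}-4,5-dimethoxyphenyl)-1-(2,4-dimethoxyphenyl)-3-hydroxy-2-(methoxymethoxy)propan-1-one, racemic syn/anti mixture | COCOC(C(O)c1cc(OC)c(OC)cc1CO[Si](c1ccccc1)(c1ccccc1)C(C)(C)C)C(=O)c1ccc(OC)cc1OC | intermediate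
13 | 1-(2-{[(tert-butyldiphenylsilyl)oxy]methyl}-4,5-dimethoxyphenyl)-3-(2,4-dimethoxyphenyl)-2-(methoxymethoxy)-3-oxopropyl acetate, racemic diastereomer mixture | COCOC(C(OC(C)=O)c1cc(OC)c(OC)cc1CO[Si](c1ccccc1)(c1ccccc1)C(C)(C)C)C(=O)c1ccc(OC)cc1OC | intermediate
14 | (Z)-3-(2-{[(tert-butyldiphenylsilyl)oxy]methyl}-4,5-dimethoxyphenyl)-1-(2,4-dimethoxyphenyl)-2-(methoxymethoxy)prop-2-en-1-one | COCO/C(=C\c1cc(OC)c(OC)cc1CO[Si](c1ccccc1)(c1ccccc1)C(C)(C)C)C(=O)c1ccc(OC)cc1OC | intermediate
15 | (Z)-3-(2-{[(tert-butyldiphenylsilyl)oxy]methyl}-4,5-dimethoxyphenyl)-1-(2,4-dimethoxyphenyl)-2-hydroxyprop-2-en-1-one (enol of the 1,2-dione) | O/C(=C\c1cc(OC)c(OC)cc1CO[Si](c1ccccc1)(c1ccccc1)C(C)(C)C)C(=O)c1ccc(OC)cc1OC | intermediate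
16 | 1-(2,4-dimethoxyphenyl)-3-[2-(hydroxymethyl)-4,5-dimethoxyphenyl]propane-1,2-dione, formed in situ | COc1ccc(C(=O)C(=O)Cc2cc(OC)c(OC)cc2CO)c(OC)c1 | intermediate
17 | (2,4-dimethoxyphenyl)(3-hydroxy-6,7-dimethoxy-3,4-dihydro-1H-isochromen-3-yl)methanone, racemic | COc1ccc(C(=O)C2(O)Cc3cc(OC)c(OC)cc3CO2)c(OC)c1 | intermediate
18 | (2,4-dimethoxyphenyl)(6,7-dimethoxy-1H-isochromen-3-yl)methanone | COc1ccc(C(=O)C2=Cc3cc(OC)c(OC)cc3CO2)c(OC)c1 | target

**Step count and risks**
- Total step count: 11.
- Longest linear sequence: 9 steps (steps 1, 2, 3, 6, 7, 8, 9, 10 and 11, from 1). The branch from 7 has 8 steps.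

Steps most likely to fail:

**Step 6.** The risks are retro-aldol, O-to-O silyl migration in the lithium aldolate, and sluggish addition to the hindered, electron-rich aldehyde. The fallback sets out from 10 and comes back at 12. Ketone 10 is converted with TMSOTf/Et3N (CH2Cl2, 0 °C) into (Z)-{[1-(2,4-dimethoxyphenyl)-2-(methoxymethoxy)ethenyl]oxy}trimethylsilane F1. This is added to aldehyde 6 under BF3·OEt2 (CH2Cl2, −78 °C) in a Mukaiyama aldol addition. The aldehyde is activated by the Lewis acid and no basic alkoxide is ever present, so the addition is irreversible. Aqueous work-up removes the silyl group and gives 12.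

**Step 9.** The risks are incomplete selectivity between the enol MOM ether and the benzylic silyl ether, and loss of the free diketone/enol on prolonged acid exposure. The fallback sets out from 14 and comes back at 18, and it closes the ring by O-alkylation instead of lactolisation.
- Buffered TBAF/AcOH first gives (Z)-1-(2,4-dimethoxyphenyl)-3-[2-(hydroxymethyl)-4,5-dimethoxyphenyl]-2-(methoxymethoxy)prop-2-en-1-one F2.
- MsCl/Et3N in CH2Cl2 then forms (Z)-2-[3-(2,4-dimethoxyphenyl)-2-(methoxymethoxy)-3-oxoprop-1-en-1-yl]-4,5-dimethoxybenzyl methanesulfonate F3. The chloride ion present converts it in the same flask to (Z)-3-[2-(chloromethyl)-4,5-dimethoxyphenyl]-1-(2,4-dimethoxyphenyl)-2-(methoxymethoxy)prop-2-en-1-one F4.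
- Wet TFA/CH2Cl2 at 0 °C releases (Z)-3-[2-(chloromethyl)-4,5-dimethoxyphenyl]-1-(2,4-dimethoxyphenyl)-2-hydroxyprop-2-en-1-one F5.
- K2CO3 in acetone closes F5 at once by intramolecular Williamson O-alkylation to give 18. C-alkylation would require a benzocyclobutene, so it does not compete.

**Step 11.** The risks are that the oxocarbenium ion next to the aroyl group forms reluctantly, and that hot acid promotes oxidation or disproportionation of the electron-rich 1H-isochromene. The fallback sets out from 17 and comes back at 18. Under neutral Mitsunobu conditions (PPh3, DIAD, THF, 0 °C to rt) the primary benzylic alcohol of the open tautomer 16 is activated. The acidic diketone enol then displaces it intramolecularly, so the C1–O2 bond is formed rather than water being lost at C3. This fallback makes no compound outside the list (F0).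

**Further compounds**
F1 | step 6 | (Z)-{[1-(2,4-dimethoxyphenyl)-2-(methoxymethoxy)ethenyl]oxy}trimethylsilane | COCO/C=C(\O[Si](C)(C)C)c1ccc(OC)cc1OC
F2 | step 9 | (Z)-1-(2,4-dimethoxyphenyl)-3-[2-(hydroxymethyl)-4,5-dimethoxyphenyl]-2-(methoxymethoxy)prop-2-en-1-one | COCO/C(=C\c1cc(OC)c(OC)cc1CO)C(=O)c1ccc(OC)cc1OC
F3 | step 9 | (Z)-2-[3-(2,4-dimethoxyphenyl)-2-(methoxymethoxy)-3-oxoprop-1-en-1-yl]-4,5-dimethoxybenzyl methanesulfonate | COCO/C(=C\c1cc(OC)c(OC)cc1COS(C)(=O)=O)C(=O)c1ccc(OC)cc1OC
F4 | step 9 | (Z)-3-[2-(chloromethyl)-4,5-dimethoxyphenyl]-1-(2,4-dimethoxyphenyl)-2-(methoxymethoxy)prop-2-en-1-one | COCO/C(=C\c1cc(OC)c(OC)cc1CCl)C(=O)c1ccc(OC)cc1OC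
F5 | step 9 | (Z)-3-[2-(chloromethyl)-4,5-dimethoxyphenyl]-1-(2,4-dimethoxyphenyl)-2-hydroxyprop-2-en-1-one | O/C(=C\c1cc(OC)c(OC)cc1CCl)C(=O)c1ccc(OC)cc1OC
F0 | step 11 | none | none
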